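I decide to weigh the protic impurity against the starting material before I look at any rate.

| flask | starting material | partner | protic impurity | precatalyst | temperature | remark | time |
|---|---|---|---|---|---|---|---|
| alpha | 0.10 M | 2 equiv | 0.050 M | 0.2 mol% | 50 °C | the very flask that is asked about, followed so far |  |
| eta | 0.10 M | 1.3 equiv | 0.050 M | 0.2 mol% | 50 °C | run made earlier |  |
| flask | 0.10 M | 2.00 equiv | 0.0500 M | 0.2 mol% | 50 °C |  | 8.0 d |

Alpha is the flask asked about, and eta differs from it in the amount of partner. So the impurity is common to both runs. The protic impurity charged, as a fraction of the starting material charged, is 50.0%; I call this the claim. If one impurity takes one starting material, the claim leaves 50.0% of the charge for product.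

- alpha (time / d: product / %): 0.625: 6.5; 1.04: 14.1; 1.67: 28.3; 3.00: 47.0; 5.00: 53.3; 8.00: 52.7
- eta (time / d: product / %): 0.250: 1.8; 0.625: 4.3; 1.25: 14.6; 2.08: 29.1; 2.50: 34.8; 4.00: 49.8

(scatter of a reading: 0.5 percentage points)

Alpha climbs faster between 1.04 d and 1.67 d than up to its first reading, so I take it that the catalyst starts slowly and the impurity gets a head start. But this comparison drifts: the impurity thins out as it works, so I expect the claim not to be paid in full. Alpha then stays flat, with 53.3% at 5.00 d and 52.7% at 8.00 d. That level of 53.0% stands 3 percentage points above what the claim leaves. Eta has less partner, 1.3 equiv, yet it reaches 49.8% at 4.00 d, so I don't look to partner for the stop in alpha.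

- elm: change nothing and wait 15 d more
- maple: at 8.0 d raise the temperature by 25 K, then wait 15 d
- oak: at 8.0 d take out 90% of the product then present, then wait 15 d
- alder: at 8.0 d add precatalyst, 50.0% of the amount charged, then wait 15 d
- cedar: at 8.0 d add partner, 100% of the amount charged, then wait 15 d

1. product, in percent of the starting material first charged, at 8.0 d
2. the option that brings most further product ("none" if no option brings more than 2 percentage points) (elm / maple / oak / alder / cedar / none)
3. product present, with what was taken out counted in, in percent of the starting material first charged, after elm
4. product present, with what was taken out counted in, in percent of the starting material first charged, after alder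

- product that was removed still counts
- the numbers in the tables scatter with a standard deviation of 0.5 percentage points
- the earlier runs do not show what temperature does; that part of a forecast is a guess
- additions bring no volume worth counting

I read alpha's charge as divided: 53.0% product and 47.0% quenched, within the claim. So I commit to 53.0% now, after elm and after alder, and to none as best, though temperature stays a guess.

The forecast gives 53% now and 53% after elm, but 73% after alder and alder as best, reading that “the catalyst dies per turnover”.

The flask gives 53.0% now, 53.0% after elm, 53.0% after alder, and none as best.

    starting material + protic impurity → quenched substrate (k = 0.991 /M/h, Ea = 76.0 kJ/mol)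
    partner + precatalyst → free catalyst + spent reagent (k = 0.282 /M/h, Ea = 79.0 kJ/mol)
    starting material + catalyst intermediate A ⇌ catalyst intermediate B (K = 67.5 /M, k = 509 /M/h, Ea = 69.0 kJ/mol, ΔH = −34.0 kJ/mol)
    catalyst intermediate C → free catalyst + product (k = 42.1 /h, Ea = 100 kJ/mol)
    partner + free catalyst → catalyst intermediate A (k = 4990 /M/h, Ea = 59.0 kJ/mol)
    catalyst intermediate B → catalyst intermediate C (k = 12.4 /h, Ea = 96.0 kJ/mol)
    (constants at 50 °C)

In the flask at 8.00 d, starting material, the limiting reagent, stands at 0%, and quenched substrate at 47.0%, below the claim of 50.0%. The run without the quench gives 99.9% of product against 53.0%, so the missing product went to the reaction of starting material with protic impurity. A neighbour flask, the same recipe with 0.20 M of protic impurity, has a claim of 200%, more than the whole charge; at 8.00 d it holds 93.3% quenched substrate and 6.68% product.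

Readings and results stem from a simulated flask for substances that don't exist.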